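**Plan**
Retrosynthesis: first the three O-benzyl bonds that mask unit 2 (the 8-aryloxyapigenin half) are cut. Then C3–C4 and O1–C2 of pyranone ring C of unit 1 (the 5-hydroxy-7-methoxyflavone half) are cut, giving a dihydroxybenzaldehyde and an aroyl sulfoxonium ylide. The remaining cuts are the ylide carbon–acyl bond, the O–C4' diaryl ether bond and the C8–O bond of unit 2.
Forward: apigenin supplies all three rings of unit 2. Its C8 is hydroxylated, and the new phenol takes up ring B of unit 1 from 4-fluorobenzaldehyde. The formyl group is raised to the acid and converted into the ylide. Ring C of unit 1 is the only ring built, and it closes last onto ring A.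
Enabling feature: in ring A of unit 1, C5 (OH) and C8a (O1) are the two ortho neighbours of C4a, and C7 (OMe) lies para to it. The ring therefore has a local mirror plane through C4a and C7, and mirror-symmetric 2,6-dihydroxy-4-methoxybenzaldehyde delivers it without protection, with either hydroxyl able to close the pyranone.
Stereochemistry: the target has no stereocentre and no hindered axis, so nothing has to be set.

Key step: step 8

Remark: flavone numbering is used throughout, with unit 1 the 7-methoxy half and unit 2 the half bearing the aryloxy group at C8. 2,6-Dihydroxy-4-methoxybenzaldehyde is assumed not to be stocked and is made in one step.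

Step 1
Reactants: 1 apigenin
Product: 2 7-(benzyloxy)-2-[4-(benzyloxy)phenyl]-5-hydroxy-4H-chromen-4-one (7,4'-di-O-benzylapigenin)
Conditions: BnBr (2.2 equiv), K2CO3 (2.5 equiv), DMF, rt to 50 °C
Reagents that add atoms: benzyl bromide, BrCc1ccccc1
Why: Williamson ether synthesis under mild carbonate conditions alkylates the free, more acidic 7- and 4'-phenols, while the 5-hydroxyl, hydrogen-bonded to the C4 carbonyl, stays free as the handle for the next step.

Step 2
Reactants: 2 7,4'-di-O-benzylapigenin
Product: 4 7-(benzyloxy)-2-[4-(benzyloxy)phenyl]-5,8-dihydroxy-4H-chromen-4-one, via potassium 8-sulfate ester 3 (not isolated)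
Conditions: K2S2O8 (1.5 equiv), aq KOH, pyridine, 0 °C to rt; acidify to pH 4–5 and filter off unchanged 2; then 2 M aq HCl, 85 °C, N2
Reagents that add atoms: K2S2O8 (dipotassium peroxodisulfate), [K+].[K+].[O-]S(=O)(=O)OOS(=O)(=O)[O-]
Why: Elbs persulfate oxidation, in which the 5-phenoxide attacks the peroxide oxygen through its para carbon C8 to give aryl sulfate 3 and acid hydrolysis of the S–O bond uncovers the 8-hydroxyl, is the classical para-hydroxylation of 7-O-alkyl-5-hydroxyflavones leading to the 5,7,8-oxygenation pattern.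

Step 3
Reactants: 4 7,4'-di-O-benzyl-5,8-dihydroxyflavone; 5 4-fluorobenzaldehyde
Product: 6 4-({7-(benzyloxy)-2-[4-(benzyloxy)phenyl]-5-hydroxy-4-oxo-4H-chromen-8-yl}oxy)benzaldehyde
Conditions: 5 (1.3 equiv), K2CO3 (1.5 equiv), degassed DMF, Ar, 90 °C
Reagents that add atoms: none
Why: Nucleophilic aromatic substitution through a Meisenheimer adduct para to the formyl group, with the free 8-phenoxide as nucleophile because the 5-hydroxyl is chelated and its anion is delocalised into the pyranone carbonyl (the selectivity behind partial 8-O-alkylation of 5,8-dihydroxyflavones), and with air excluded to prevent oxidation to the quinone.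

Step 4
Reactants: 6 5-hydroxy diaryl ether aldehyde
Product: 7 4-({5,7-bis(benzyloxy)-2-[4-(benzyloxy)phenyl]-4-oxo-4H-chromen-8-yl}oxy)benzaldehyde
Conditions: BnBr (1.5 equiv), K2CO3 (3 equiv), Bu4NI (cat.), DMF, 70 °C
Reagents that add atoms: benzyl bromide, BrCc1ccccc1
Why: Williamson ether synthesis under forcing conditions (excess base, iodide catalysis, heat) overcomes the hydrogen bond of the 5-hydroxyl, which must be capped so that no phenoxide competes for the acid chloride or consumes methylide in step 6.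

Step 5
Reactants: 7 tribenzyl aldehyde
Product: 8 4-({5,7-bis(benzyloxy)-2-[4-(benzyloxy)phenyl]-4-oxo-4H-chromen-8-yl}oxy)benzoic acid
Conditions: NaClO2 (2 equiv), NaH2PO4 (2 equiv), 2-methyl-2-butene (20 equiv), THF/t-BuOH/H2O, rt
Reagents that add atoms: NaClO2 (sodium chlorite), [Na+].[O-]Cl=O
Why: Pinnick oxidation converts the aryl aldehyde into the acid under buffered mild conditions, and the large excess of 2-methyl-2-butene traps HOCl before it can chlorinate the electron-rich C6 or C3 positions.

Step 6
Reactants: 8 tribenzyl acid; 9 trimethylsulfoxonium iodide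
Product: 12 dimethylsulfoxonium 2-[4-({5,7-bis(benzyloxy)-2-[4-(benzyloxy)phenyl]-4-oxo-4H-chromen-8-yl}oxy)phenyl]-2-oxoethylide, via dimethylsulfoxonium methylide 10 (not isolated), via acid chloride 11 (not isolated)
Conditions: 8, (COCl)2 (1.5 equiv), DMF (cat.), CH2Cl2, 0 °C to rt, evaporate; separately 9 (2.5 equiv), KOtBu (2.4 equiv), THF, reflux, 2 h; crude 11 in THF added at 0 °C, 1 h, prompt aqueous quench
Reagents that add atoms: oxalyl chloride, O=C(Cl)C(=O)Cl (supplies the chlorine of 11)
Why: Acylation of the Corey–Chaykovsky methylide by an aroyl chloride, with a second equivalent of 10 removing the acidic proton to give the stabilised keto ylide, should be chemoselective because the acid chloride reacts at 0 °C far faster than the flavone of unit 2, whose C2=C3 bond is a doubly donor-substituted vinylogous ester and a poor acceptor for conjugate methylenation.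

Step 7
Reactants: 13 2,4,6-trihydroxybenzaldehyde
Product: 14 2,6-dihydroxy-4-methoxybenzaldehyde
Conditions: Me2SO4 (1.0 equiv), K2CO3 (1.0 equiv), acetone, rt to 40 °C
Reagents that add atoms: dimethyl sulfate, COS(=O)(=O)OC
Why: Selective Williamson-type O-methylation works because the 4-hydroxyl, para to the formyl group and not hydrogen-bonded, is the most acidic and is ionised first by one equivalent of base, while the two ortho hydroxyls are held by the carbonyl, as in the familiar 4-O-alkylation of 2,4,6-trihydroxyphenyl carbonyl compounds.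

Step 8
Reactants: 14 2,6-dihydroxy-4-methoxybenzaldehyde; 12 aroyl sulfoxonium ylide
Product: 16 5,7-bis(benzyloxy)-2-[4-(benzyloxy)phenyl]-8-[4-(5-hydroxy-7-methoxy-4-oxo-4H-chromen-2-yl)phenoxy]-4H-chromen-4-one, via 1,3-diketone 15 (not isolated)
Conditions: 14 (2 equiv), [Cp*RhCl2]2 (5 mol %), AgSbF6 (20 mol %), PivOH (1 equiv), DCE, 100 °C, Ar
Reagents that add atoms: none
Why: Chloride abstraction by AgSbF6 gives a cationic Cp*Rh complex of trivalent rhodium that binds one phenoxide of 14 and cleaves the neighbouring formyl C–H bond by concerted metalation–deprotonation (pivalate as proton shuttle), forming a five-membered acyl rhodacycle. Ylide 12 binds through carbon and expels DMSO to leave a rhodium carbene, migratory insertion of the acyl ligand makes C3–C4, and protonolysis frees diketone 15 and returns the catalyst. Ring C of unit 1 closes when an ortho hydroxyl of 15 adds to the aroyl ketone carbon C2 (6-exo-trig hemiketalisation, O1–C2) and water is lost under the acidic medium to give the conjugated 4-pyranone. The closest known reaction type is the Cp*Rh-catalysed annulation of salicylaldehydes with aroyl sulfoxonium ylides to 2-arylchromones, applied here to a larger ylide, and no stereocentre is formed. The selectivity needed is metalation of the formyl C–H bond rather than an aryl C–H bond of 14 or the ortho C–H bond of the aroyl ring of 12; the phenoxide chelate secures it and the excess of 14 suppresses self-annulation of the ylide, while the direction of ring closure is not an issue because the two hydroxyls are mirror-related and the spectator one ends up as the hydrogen-bonded 5-OH. In 12 the position peri to the flavone carbonyl carries OBn, so that ketone cannot direct a competing metalation, and the benzyl ethers, the diaryl ether and the pyranone are inert to the catalyst.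

Step 9
Reactants: 16 tribenzyl biflavone ether
Product: 17 5,7-dihydroxy-8-[4-(5-hydroxy-7-methoxy-4-oxo-4H-chromen-2-yl)phenoxy]-2-(4-hydroxyphenyl)-4H-chromen-4-one (CNP0424791.0)
Conditions: H2 (1 atm), Pd/C (10 wt %), THF/MeOH, rt
Reagents that add atoms: none
Why: Catalytic hydrogenolysis cleaves the three benzylic C–O bonds and leaves the methyl ether, the diaryl ether and both pyranone double bonds untouched, and its neutral medium rules out the acid-induced Wessely–Moser ring opening and reclosure that would move the aryloxy group of unit 2 from C8 to C6.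

**Compound list**
1 | apigenin | O=c1cc(-c2ccc(O)cc2)oc2cc(O)cc(O)c12 | starting material
2 | 7,4'-di-O-benzylapigenin | O=c1cc(-c2ccc(OCc3ccccc3)cc2)oc2cc(OCc3ccccc3)cc(O)c12 | intermediate
3 | potassium 7-(benzyloxy)-2-[4-(benzyloxy)phenyl]-5-hydroxy-4-oxo-4H-chromen-8-yl sulfate | O=c1cc(-c2ccc(OCc3ccccc3)cc2)oc2c(OS(=O)(=O)[O-])c(OCc3ccccc3)cc(O)c12.[K+] | intermediate
4 | 7-(benzyloxy)-2-[4-(benzyloxy)phenyl]-5,8-dihydroxy-4H-chromen-4-one | O=c1cc(-c2ccc(OCc3ccccc3)cc2)oc2c(O)c(OCc3ccccc3)cc(O)c12 | intermediate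
5 | 4-fluorobenzaldehyde | O=Cc1ccc(F)cc1 | starting material
6 | 4-({7-(benzyloxy)-2-[4-(benzyloxy)phenyl]-5-hydroxy-4-oxo-4H-chromen-8-yl}oxy)benzaldehyde | O=Cc1ccc(Oc2c(OCc3ccccc3)cc(O)c3c(=O)cc(-c4ccc(OCc5ccccc5)cc4)oc23)cc1 | intermediate
7 | 4-({5,7-bis(benzyloxy)-2-[4-(benzyloxy)phenyl]-4-oxo-4H-chromen-8-yl}oxy)benzaldehyde | O=Cc1ccc(Oc2c(OCc3ccccc3)cc(OCc3ccccc3)c3c(=O)cc(-c4ccc(OCc5ccccc5)cc4)oc23)cc1 | intermediate
8 | 4-({5,7-bis(benzyloxy)-2-[4-(benzyloxy)phenyl]-4-oxo-4H-chromen-8-yl}oxy)benzoic acid | O=C(O)c1ccc(Oc2c(OCc3ccccc3)cc(OCc3ccccc3)c3c(=O)cc(-c4ccc(OCc5ccccc5)cc4)oc23)cc1 | intermediate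
9 | trimethylsulfoxonium iodide | C[S+](C)(C)=O.[I-] | starting material
10 | dimethylsulfoxonium methylide | CS(C)(=O)=C | intermediate
11 | 4-({5,7-bis(benzyloxy)-2-[4-(benzyloxy)phenyl]-4-oxo-4H-chromen-8-yl}oxy)benzoyl chloride | O=C(Cl)c1ccc(Oc2c(OCc3ccccc3)cc(OCc3ccccc3)c3c(=O)cc(-c4ccc(OCc5ccccc5)cc4)oc23)cc1 | intermediate
12 | dimethylsulfoxonium 2-[4-({5,7-bis(benzyloxy)-2-[4-(benzyloxy)phenyl]-4-oxo-4H-chromen-8-yl}oxy)phenyl]-2-oxoethylide | CS(C)(=O)=CC(=O)c1ccc(Oc2c(OCc3ccccc3)cc(OCc3ccccc3)c3c(=O)cc(-c4ccc(OCc5ccccc5)cc4)oc23)cc1 | intermediate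
13 | 2,4,6-trihydroxybenzaldehyde | O=Cc1c(O)cc(O)cc1O | starting material
14 | 2,6-dihydroxy-4-methoxybenzaldehyde | COc1cc(O)c(C=O)c(O)c1 | intermediate
15 | 1-(2,6-dihydroxy-4-methoxyphenyl)-3-[4-({5,7-bis(benzyloxy)-2-[4-(benzyloxy)phenyl]-4-oxo-4H-chromen-8-yl}oxy)phenyl]propane-1,3-dione | COc1cc(O)c(C(=O)CC(=O)c2ccc(Oc3c(OCc4ccccc4)cc(OCc4ccccc4)c4c(=O)cc(-c5ccc(OCc6ccccc6)cc5)oc34)cc2)c(O)c1 | intermediate
16 | 5,7-bis(benzyloxy)-2-[4-(benzyloxy)phenyl]-8-[4-(5-hydroxy-7-methoxy-4-oxo-4H-chromen-2-yl)phenoxy]-4H-chromen-4-one | COc1cc(O)c2c(=O)cc(-c3ccc(Oc4c(OCc5ccccc5)cc(OCc5ccccc5)c5c(=O)cc(-c6ccc(OCc7ccccc7)cc6)oc45)cc3)oc2c1 | intermediate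
17 | 5,7-dihydroxy-8-[4-(5-hydroxy-7-methoxy-4-oxo-4H-chromen-2-yl)phenoxy]-2-(4-hydroxyphenyl)-4H-chromen-4-one (CNP0424791.0) | COc1cc(O)c2c(=O)cc(-c3ccc(Oc4c(O)cc(O)c5c(=O)cc(-c6ccc(O)cc6)oc45)cc3)oc2c1 | target

Total step count: 9
Longest linear sequence: 8 steps (steps 1–6, 8 and 9, from apigenin)

**Steps most likely to fail**

Step 8. C3–C4 formation could stall in three ways. The ylide could self-annulate through ortho C–H metalation of its own aroyl ring. The electron-rich acyl rhodium intermediate could decarbonylate. The free resorcinol unit could tie up the catalyst. The fallback sets out from acid chloride 11 (first operation of step 6) and forms C2–C3 by enolate acylation in the manner of a Baker–Venkataraman synthesis. Purchased 2',6'-dihydroxy-4'-methoxyacetophenone F1 is converted with LiN(SiMe3)2 (4.5 equiv, THF, −78 to −10 °C) into its trilithium salt. This salt is C-acylated by 11 to give diketone 15, which is isolated in this variant. TsOH·H2O (cat.) in refluxing toluene then closes ring C, and the route is rejoined at 16.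

Step 2. The phenoxide of 2 dissolves poorly in aqueous alkali, which limits conversion, and the hydroquinone formed may be oxidised further by persulfate. The fallback sets out from 2 and installs the C8 oxygen through a halide.
- BnBr, K2CO3 and Bu4NI in DMF at 80 °C give 5,7,4'-tri-O-benzylapigenin F2.
- NIS in DMF iodinates the fully alkylated ring A at C8, the less flanked of its two activated positions, to give 8-iodo-5,7,4'-tri-O-benzylapigenin F3.
- Miyaura borylation (B2pin2, PdCl2(dppf), KOAc, dioxane, 90 °C) gives 8-(pinacolboryl)-5,7,4'-tri-O-benzylapigenin F4.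
- NaBO3·4H2O in THF/H2O oxidises the C–B bond to give 8-hydroxy-5,7,4'-tri-O-benzylapigenin F5.
- Substitution on 5 under the conditions of step 3 then rejoins the route at 7.

Steps 2–4 are bypassed and no hydroquinone is handled.

Step 3. At the temperature the substitution needs, the hydroquinone monoanion may be oxidised to the quinone, and the flanked 8-phenoxide may attack the fluoroarene too slowly. The fallback sets out from 4 and transfers the aryl group by ligand coupling at trivalent iodine near room temperature. [4-(Methoxycarbonyl)phenyl](2,4,6-trimethoxyphenyl)iodonium tosylate F6 is made in one pot from methyl 4-iodobenzoate (mCPBA, TsOH·H2O, MeCN, then 1,3,5-trimethoxybenzene). It arylates the 8-phenoxide of 4 (K2CO3, MeCN, 40 °C, Ar) with transfer of the electron-poor aryl group, giving methyl 4-({7-(benzyloxy)-2-[4-(benzyloxy)phenyl]-5-hydroxy-4-oxo-4H-chromen-8-yl}oxy)benzoate F7. Benzylation as in step 4 gives methyl 4-({5,7-bis(benzyloxy)-2-[4-(benzyloxy)phenyl]-4-oxo-4H-chromen-8-yl}oxy)benzoate F8. LiOH in THF/H2O at rt followed by dilute HCl rejoins the route at 8, replacing steps 3–5.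

**Further compounds**
F1 | step 8 | 2',6'-dihydroxy-4'-methoxyacetophenone (purchased) | CC(=O)c1c(O)cc(OC)cc1O
F2 | step 2 | 5,7,4'-tri-O-benzylapigenin | O=c1cc(-c2ccc(OCc3ccccc3)cc2)oc2cc(OCc3ccccc3)cc(OCc3ccccc3)c12
F3 | step 2 | 8-iodo-5,7,4'-tri-O-benzylapigenin | O=c1cc(-c2ccc(OCc3ccccc3)cc2)oc2c(I)c(OCc3ccccc3)cc(OCc3ccccc3)c12
F4 | step 2 | 8-(pinacolboryl)-5,7,4'-tri-O-benzylapigenin | CC1(C)OB(OC1(C)C)c1c(OCc2ccccc2)cc(OCc2ccccc2)c2c(=O)cc(-c3ccc(OCc4ccccc4)cc3)oc12
F5 | step 2 | 8-hydroxy-5,7,4'-tri-O-benzylapigenin | O=c1cc(-c2ccc(OCc3ccccc3)cc2)oc2c(O)c(OCc3ccccc3)cc(OCc3ccccc3)c12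
F6 | step 3 | [4-(methoxycarbonyl)phenyl](2,4,6-trimethoxyphenyl)iodonium tosylate | COC(=O)c1ccc([I+]c2c(OC)cc(OC)cc2OC)cc1.Cc1ccc(S(=O)(=O)[O-])cc1
F7 | step 3 | methyl 4-({7-(benzyloxy)-2-[4-(benzyloxy)phenyl]-5-hydroxy-4-oxo-4H-chromen-8-yl}oxy)benzoate | COC(=O)c1ccc(Oc2c(OCc3ccccc3)cc(O)c3c(=O)cc(-c4ccc(OCc5ccccc5)cc4)oc23)cc1
F8 | step 3 | methyl 4-({5,7-bis(benzyloxy)-2-[4-(benzyloxy)phenyl]-4-oxo-4H-chromen-8-yl}oxy)benzoate | COC(=O)c1ccc(Oc2c(OCc3ccccc3)cc(OCc3ccccc3)c3c(=O)cc(-c4ccc(OCc5ccccc5)cc4)oc23)cc1
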